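**Strategy.** The route rests on cutting the C1–C5 bond of the spiro[4.5]decane. The six-membered ring (C6–C10, with the C8 oxygen and methyls on C6 and C10) is a dearomatised 3,5-dimethylphenol whose para carbon is the spiro atom C5. A phenoxide carrying the chain C4(OSi)–C3–C2(isopropenyl)–C1(OTs) at that carbon therefore closes the cyclopentane by ipso-alkylation, forming the quaternary centre and the cross-conjugated dienone in one operation. The precursor is an open-chain (2S,4R)-tosylate in which the phenol is masked as an aryl silyl ether; fluoride releases the phenoxide in the flask, so no strong base meets the elimination-prone tosylate.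

Key step: step 7

Remark on the chemistry: atom numbers are those of the spiro[4.5]decane (C1–C4 cyclopentane, C5 spiro atom, C6–C10 six-membered ring) and are also used for the matching atoms of the open-chain intermediates. The ligand antipodes in steps 2, 5 and 8 are assigned by analogy with simpler cyclic enones and aryl ketones; the opposite antipode would be used if a first run showed the other sense.

**Step 1**
Reactants: 1 4-bromo-3,5-dimethylphenol
Product: 2 tert-butyl(4-bromo-3,5-dimethylphenoxy)dimethylsilane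
Conditions: TBSCl, imidazole, DMF, rt
Reagents that add atoms: tert-butyldimethylsilyl chloride, CC(C)(C)[Si](C)(C)Cl
Why: Imidazole-mediated O-silylation of a phenol; the aryl silyl ether hides the acidic OH during halogen–lithium exchange and later serves as the latent phenoxide.

**Step 2**
Reactants: 3 2(5H)-furanone; 4 isopropenylboronic acid pinacol ester
Product: 5 (S)-4-(prop-1-en-2-yl)dihydrofuran-2(3H)-one
Conditions: [RhCl(C2H4)2]2 (2.5 mol%), (S)-BINAP (5.5 mol%), aq. KOH (0.3 equiv), 1,4-dioxane/H2O 10:1, 40 °C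
Reagents that add atoms: none
Why: Rh(I)/BINAP-catalysed asymmetric conjugate addition of an alkenylboron reagent to an unsaturated lactone (Hayashi–Miyaura reaction); the chiral Rh–alkenyl species adds to one enantioface of the butenolide and so sets C2 as (S).

**Step 3**
Reactants: 2 tert-butyl(4-bromo-3,5-dimethylphenoxy)dimethylsilane; 5 (S)-4-(prop-1-en-2-yl)dihydrofuran-2(3H)-one
Product: 7 (S)-1-{4-[(tert-butyldimethylsilyl)oxy]-2,6-dimethylphenyl}-4-hydroxy-3-(prop-1-en-2-yl)butan-1-one, via aryllithium 6 (not isolated)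
Conditions: 2, n-BuLi, THF, −78 °C; then 5, −78 °C; AcOH quench at −78 °C
Reagents that add atoms: none
Why: Bromine–lithium exchange followed by acyl substitution on the lactone; the lithium lactolate is stable at −78 °C and the di-ortho-substituted aryl ketone it releases is too hindered for a second addition, so the γ-hydroxy ketone results with C2 untouched.

**Step 4**
Reactants: 7 (S)-1-{4-[(tert-butyldimethylsilyl)oxy]-2,6-dimethylphenyl}-4-hydroxy-3-(prop-1-en-2-yl)butan-1-one
Product: 8 (S)-4-{4-[(tert-butyldimethylsilyl)oxy]-2,6-dimethylphenyl}-4-oxo-2-(prop-1-en-2-yl)butyl 4-methylbenzenesulfonate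
Conditions: TsCl, pyridine, DMAP (cat.), CH2Cl2, 0 °C
Reagents that add atoms: 4-toluenesulfonyl chloride, Cc1ccc(S(=O)(=O)Cl)cc1
Why: Sulfonylation of the only free (primary) hydroxyl; the weakly basic medium does not enolise the γ-sulfonyloxy ketone, and tosylating before the reduction means the ketone is reduced without a free OH in the molecule.

**Step 5**
Reactants: 8 (S)-4-{4-[(tert-butyldimethylsilyl)oxy]-2,6-dimethylphenyl}-4-oxo-2-(prop-1-en-2-yl)butyl 4-methylbenzenesulfonate
Product: 9 (2S,4R)-4-{4-[(tert-butyldimethylsilyl)oxy]-2,6-dimethylphenyl}-4-hydroxy-2-(prop-1-en-2-yl)butyl 4-methylbenzenesulfonate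
Conditions: (S)-Me-CBS (20 mol%), catecholborane, toluene, −40 → −20 °C; MeOH, pH 7 buffer; crude product used directly
Reagents that add atoms: none
Why: Corey–Bakshi–Shibata reduction in which the twisted 2,6-dimethylaryl group is the large and the CH2 chain the small ketone substituent, so the (S)-oxazaborolidine should give the (4R)-carbinol under catalyst control (the remote C2 centre has little say); catecholborane is chosen because it leaves the isopropenyl group alone at low temperature.

**Step 6**
Reactants: 9 (2S,4R)-4-{4-[(tert-butyldimethylsilyl)oxy]-2,6-dimethylphenyl}-4-hydroxy-2-(prop-1-en-2-yl)butyl 4-methylbenzenesulfonate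
Product: 10 (2S,4R)-4-[(tert-butyldimethylsilyl)oxy]-4-{4-[(tert-butyldimethylsilyl)oxy]-2,6-dimethylphenyl}-2-(prop-1-en-2-yl)butyl 4-methylbenzenesulfonate
Conditions: TBSOTf, 2,6-lutidine, CH2Cl2, −78 → 0 °C
Reagents that add atoms: tert-butyldimethylsilyl trifluoromethanesulfonate, CC(C)(C)[Si](C)(C)OS(=O)(=O)C(F)(F)F
Why: Silyl triflate/lutidine silylation is fast enough for the hindered benzylic alcohol and caps it before it can displace the tosylate to form a tetrahydrofuran; only the O–H bond reacts, so C4 keeps its configuration.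

**Step 7**
Reactants: 10 (2S,4R)-4-[(tert-butyldimethylsilyl)oxy]-4-{4-[(tert-butyldimethylsilyl)oxy]-2,6-dimethylphenyl}-2-(prop-1-en-2-yl)butyl 4-methylbenzenesulfonate
Product: 12 (2S,4R)-4-[(tert-butyldimethylsilyl)oxy]-6,10-dimethyl-2-(prop-1-en-2-yl)spiro[4.5]deca-6,9-dien-8-one, via tetrabutylammonium phenoxide 11 (not isolated)
Conditions: TBAF (1.05 equiv), THF/t-BuOH 4:1, 0.005 M, 0 → 40 °C
Reagents that add atoms: none
Why: Fluoride cleaves the aryl O–Si bond far faster than the hindered secondary alkyl O–Si bond, so phenoxide 11 forms without any excess strong base, and its para carbon C5 then attacks C1 in an intramolecular SN2 reaction that expels tosylate (phenoxide ipso-alkylation, Ar1-5 participation, the known route from 4-(4-sulfonyloxybutyl)phenoxides to spiro[4.5]decadienones). The cyclopentane closes in a 5-exo-tet mode by forming C5–C1, and because C5 becomes quaternary the cross-conjugated dienone cannot tautomerise back to a phenol. No stereocentre is created (C5 carries two constitutionally identical ring arms at this stage) and no bond at C2 or C4 is broken, so both configurations pass through unchanged. The step needs para C-alkylation in preference to O-alkylation, E2 loss of the allylic C2–H, fluoride substitution or loss of silanolate to a quinone methide: the four-atom tether reaches only C5, the oxygen is out of reach and high dilution suppresses intermolecular etherification, the ring carbons next to C5 carry methyl groups, the phenoxide is the only base present, one equivalent of fluoride is consumed at silicon, and silanolate is a poor leaving group at this temperature. The two ortho methyls hold the C4–H in the arene plane and the C4–C3 bond perpendicular to it, which places C1 over the π lobe of C5.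

**Step 8**
Reactants: 12 (2S,4R)-4-[(tert-butyldimethylsilyl)oxy]-6,10-dimethyl-2-(prop-1-en-2-yl)spiro[4.5]deca-6,9-dien-8-one
Product: 14 (2S,4R,5R,10R)-4-[(tert-butyldimethylsilyl)oxy]-6,10-dimethyl-2-(prop-1-en-2-yl)spiro[4.5]dec-6-en-8-one, via silyl dienol ether 13 (not isolated)
Conditions: Cu(OAc)2·H2O (5 mol%), (S)-DTBM-SEGPHOS (5.5 mol%), (EtO)2MeSiH (1.2 equiv), toluene, 0 °C → rt; then 0.5 M HCl, THF, 0 °C
Reagents that add atoms: none
Why: CuH-catalysed asymmetric conjugate reduction used as a desymmetrisation of a 4,4-disubstituted cyclohexadienone: the C4 arm, whose silyloxy group points over C10, shields the face syn to C4 so that hydride should arrive from the C1 face, the bulky chiral bisphosphine selects between the two diastereotopic double bonds and its (S)-antipode is expected to be matched with attack at C10, which sets C10 (methyl syn to C4) and makes C5 stereogenic in the same event, while the enolate stays as silyl dienol ether 13 and so protects the second double bond from reduction.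

**Step 9**
Reactants: 14 (2S,4R,5R,10R)-4-[(tert-butyldimethylsilyl)oxy]-6,10-dimethyl-2-(prop-1-en-2-yl)spiro[4.5]dec-6-en-8-one
Product: 16 (2S,4R,5R,9R,10S)-4-[(tert-butyldimethylsilyl)oxy]-9-hydroxy-6,10-dimethyl-2-(prop-1-en-2-yl)spiro[4.5]dec-6-en-8-one, via potassium dienolate 15 (not isolated)
Conditions: KHMDS, THF, −78 °C; 2-(phenylsulfonyl)-3-phenyloxaziridine, −78 °C; AcOH quench
Reagents that add atoms: 2-(phenylsulfonyl)-3-phenyloxaziridine, O=S(=O)(c1ccccc1)N1OC1c1ccccc1
Why: Kinetic deprotonation of the enone at the α′ carbon C9 gives the cross-conjugated dienolate, which the oxaziridine should hydroxylate (Davis oxidation) on the face away from the adjacent C10 methyl and the C4 arm, setting C9 trans to the methyl; the reagent does not touch the isopropenyl group.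

**Step 10**
Reactants: 16 (2S,4R,5R,9R,10S)-4-[(tert-butyldimethylsilyl)oxy]-9-hydroxy-6,10-dimethyl-2-(prop-1-en-2-yl)spiro[4.5]dec-6-en-8-one
Product: 17 (2S,4R,5R,9R,10S)-4-[(tert-butyldimethylsilyl)oxy]-6,10-dimethyl-8-oxo-2-(prop-1-en-2-yl)spiro[4.5]dec-6-en-9-yl acetate
Conditions: Ac2O, pyridine, DMAP (cat.), CH2Cl2, 0 °C → rt
Reagents that add atoms: acetic anhydride, CC(=O)OC(C)=O
Why: DMAP-catalysed acetylation of a secondary α-ketol; the trans acetoxy/methyl arrangement is also expected to be the more stable one, so enolisation at C9 should not erode it.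

**Step 11**
Reactants: 17 (2S,4R,5R,9R,10S)-4-[(tert-butyldimethylsilyl)oxy]-6,10-dimethyl-8-oxo-2-(prop-1-en-2-yl)spiro[4.5]dec-6-en-9-yl acetate
Product: 18 (2S,4R,5R,9R,10S)-4-hydroxy-6,10-dimethyl-8-oxo-2-(prop-1-en-2-yl)spiro[4.5]dec-6-en-9-yl acetate
Conditions: HF·pyridine, pyridine/THF, 0 °C → rt
Reagents that add atoms: none
Why: Acidic fluoride cleavage of the secondary silyl ether, which spares the acetate and never generates the C4 alkoxide that could trigger retro-vinylogous-aldol cleavage of the C4–C5 bond.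

**Step 12**
Reactants: 18 (2S,4R,5R,9R,10S)-4-hydroxy-6,10-dimethyl-8-oxo-2-(prop-1-en-2-yl)spiro[4.5]dec-6-en-9-yl acetate
Product: 19 (2S,4R,5R,9R,10S)-9-acetoxy-6,10-dimethyl-8-oxo-2-(prop-1-en-2-yl)spiro[4.5]dec-6-en-4-yl 2-methylpropanoate
Conditions: i-PrCOCl, pyridine, DMAP (cat.), CH2Cl2, 0 °C → rt
Reagents that add atoms: isobutyryl chloride, CC(C)C(Cl)=O
Why: Acylation of the hindered secondary alcohol with an acid chloride under nucleophilic catalysis; only the O–H bond reacts, so C4 is retained and the two esters end up on the correct oxygens.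

**Compound list**
1 | 4-bromo-3,5-dimethylphenol | Cc1cc(O)cc(C)c1Br | starting material
2 | tert-butyl(4-bromo-3,5-dimethylphenoxy)dimethylsilane | Cc1cc(O[Si](C)(C)C(C)(C)C)cc(C)c1Br | intermediate
3 | 2(5H)-furanone | O=C1C=CCO1 | starting material
4 | isopropenylboronic acid pinacol ester | C=C(C)B1OC(C)(C)C(C)(C)O1 | starting material
5 | (S)-4-(prop-1-en-2-yl)dihydrofuran-2(3H)-one | C=C(C)[C@@H]1CC(=O)OC1 | intermediate
6 | {4-[(tert-butyldimethylsilyl)oxy]-2,6-dimethylphenyl}lithium (not isolated) | Cc1cc(O[Si](C)(C)C(C)(C)C)cc(C)c1[Li] | intermediate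
7 | (S)-1-{4-[(tert-butyldimethylsilyl)oxy]-2,6-dimethylphenyl}-4-hydroxy-3-(prop-1-en-2-yl)butan-1-one | C=C(C)[C@@H](CO)CC(=O)c1c(C)cc(O[Si](C)(C)C(C)(C)C)cc1C | intermediate
8 | (S)-4-{4-[(tert-butyldimethylsilyl)oxy]-2,6-dimethylphenyl}-4-oxo-2-(prop-1-en-2-yl)butyl 4-methylbenzenesulfonate | C=C(C)[C@@H](COS(=O)(=O)c1ccc(C)cc1)CC(=O)c1c(C)cc(O[Si](C)(C)C(C)(C)C)cc1C | intermediate
9 | (2S,4R)-4-{4-[(tert-butyldimethylsilyl)oxy]-2,6-dimethylphenyl}-4-hydroxy-2-(prop-1-en-2-yl)butyl 4-methylbenzenesulfonate | C=C(C)[C@@H](COS(=O)(=O)c1ccc(C)cc1)C[C@@H](O)c1c(C)cc(O[Si](C)(C)C(C)(C)C)cc1C | intermediate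
10 | (2S,4R)-4-[(tert-butyldimethylsilyl)oxy]-4-{4-[(tert-butyldimethylsilyl)oxy]-2,6-dimethylphenyl}-2-(prop-1-en-2-yl)butyl 4-methylbenzenesulfonate (cyclisation precursor) | C=C(C)[C@@H](COS(=O)(=O)c1ccc(C)cc1)C[C@@H](O[Si](C)(C)C(C)(C)C)c1c(C)cc(O[Si](C)(C)C(C)(C)C)cc1C | intermediate
11 | tetrabutylammonium 4-[(1R,3S)-1-[(tert-butyldimethylsilyl)oxy]-3-(prop-1-en-2-yl)-4-(tosyloxy)butyl]-3,5-dimethylphenoxide (not isolated) | C=C(C)[C@@H](COS(=O)(=O)c1ccc(C)cc1)C[C@@H](O[Si](C)(C)C(C)(C)C)c1c(C)cc([O-])cc1C.CCCC[N+](CCCC)(CCCC)CCCC | intermediate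
12 | (2S,4R)-4-[(tert-butyldimethylsilyl)oxy]-6,10-dimethyl-2-(prop-1-en-2-yl)spiro[4.5]deca-6,9-dien-8-one | C=C(C)[C@@H]1C[C@@H](O[Si](C)(C)C(C)(C)C)C2(C1)C(C)=CC(=O)C=C2C | intermediate
13 | (2S,4R,5R,10R)-4-[(tert-butyldimethylsilyl)oxy]-8-[(diethoxy(methyl)silyl)oxy]-6,10-dimethyl-2-(prop-1-en-2-yl)spiro[4.5]deca-6,8-diene (not isolated) | C=C(C)[C@@H]1C[C@@H](O[Si](C)(C)C(C)(C)C)[C@@]2(C1)C(C)=CC(O[Si](C)(OCC)OCC)=C[C@H]2C | intermediate
14 | (2S,4R,5R,10R)-4-[(tert-butyldimethylsilyl)oxy]-6,10-dimethyl-2-(prop-1-en-2-yl)spiro[4.5]dec-6-en-8-one | C=C(C)[C@@H]1C[C@@H](O[Si](C)(C)C(C)(C)C)[C@@]2(C1)C(C)=CC(=O)C[C@H]2C | intermediate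
15 | potassium (2S,4R,5R,10R)-4-[(tert-butyldimethylsilyl)oxy]-6,10-dimethyl-2-(prop-1-en-2-yl)spiro[4.5]deca-6,8-dien-8-olate (not isolated) | C=C(C)[C@@H]1C[C@@H](O[Si](C)(C)C(C)(C)C)[C@@]2(C1)C(C)=CC([O-])=C[C@H]2C.[K+] | intermediate
16 | (2S,4R,5R,9R,10S)-4-[(tert-butyldimethylsilyl)oxy]-9-hydroxy-6,10-dimethyl-2-(prop-1-en-2-yl)spiro[4.5]dec-6-en-8-one | C=C(C)[C@@H]1C[C@@H](O[Si](C)(C)C(C)(C)C)[C@@]2(C1)C(C)=CC(=O)[C@H](O)[C@H]2C | intermediate
17 | (2S,4R,5R,9R,10S)-4-[(tert-butyldimethylsilyl)oxy]-6,10-dimethyl-8-oxo-2-(prop-1-en-2-yl)spiro[4.5]dec-6-en-9-yl acetate | C=C(C)[C@@H]1C[C@@H](O[Si](C)(C)C(C)(C)C)[C@@]2(C1)C(C)=CC(=O)[C@H](OC(C)=O)[C@H]2C | intermediate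
18 | (2S,4R,5R,9R,10S)-4-hydroxy-6,10-dimethyl-8-oxo-2-(prop-1-en-2-yl)spiro[4.5]dec-6-en-9-yl acetate | C=C(C)[C@@H]1C[C@@H](O)[C@@]2(C1)C(C)=CC(=O)[C@H](OC(C)=O)[C@H]2C | intermediate
19 | (2S,4R,5R,9R,10S)-9-acetoxy-6,10-dimethyl-8-oxo-2-(prop-1-en-2-yl)spiro[4.5]dec-6-en-4-yl 2-methylpropanoate | C=C(C)[C@@H]1C[C@@H](OC(=O)C(C)C)[C@@]2(C1)C(C)=CC(=O)[C@H](OC(C)=O)[C@H]2C | target

**Step count**
Total: 12 steps. Longest linear sequence: 11 steps (steps 2–12 from 2(5H)-furanone; equally steps 1 and 3–12 from the bromophenol).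

**Steps most likely to fail**

Step 8. The hydride may be delivered to the other double bond (C6=C7) or from the C4 face, because the matched ligand cannot by itself tell attack at C10 from the C1 face apart from attack at C6 from the C4 face; that choice rests on the steric bias of the silyloxy arm alone. Turnover may also stall at the fully substituted β-carbon next to the quaternary C5. The fallback replaces the metal hydride by biocatalysis and sets out from 12: the dienone would be incubated with a panel of Old Yellow Enzyme-type ene-reductases (NADP+, glucose, glucose dehydrogenase, phosphate buffer pH 7 with DMSO as cosolvent, 30 °C). This enzyme class is known to reduce one double bond of 4,4-disubstituted cyclohexa-2,5-dienones by flavin hydride transfer to a β-carbon and protonation at the α-carbon, and isoforms of opposite site preference are available. The isoform that gives the required isomer would be used and the route is rejoined at 14; no compound outside the list is made on this path (F0).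

Step 5. Hydride transfer to a carbonyl flanked by two ortho methyls may be slow, which would lower facial discrimination, and the product may cyclise to a tetrahydrofuran during a prolonged reaction or work-up. The fallback gives up catalyst control in favour of separation with recycling and sets out from 8: Luche reduction (NaBH4, CeCl3·7H2O, MeOH/THF, −40 °C, NH4Cl quench) should give 9 together with its C4 epimer, (2S,4S)-4-{4-[(tert-butyldimethylsilyl)oxy]-2,6-dimethylphenyl}-4-hydroxy-2-(prop-1-en-2-yl)butyl 4-methylbenzenesulfonate F1. Because C2 is already fixed the two are diastereomers and would be separated by chromatography; the unwanted epimer is returned to 8 by Dess–Martin oxidation (NaHCO3, CH2Cl2) and recycled, and the route is rejoined at 9.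

Step 7. Fluoride may attack the tosylate, or ring closure at the doubly flanked ipso carbon may be slow enough for intermolecular O-alkylation or elimination to compete. The fallback changes the nucleofuge and separates phenol release from ring closure, setting out from 10: a Finkelstein reaction (NaI, acetone, 50 °C) would give tert-butyl{4-[(1R,3S)-1-[(tert-butyldimethylsilyl)oxy]-4-iodo-3-(prop-1-en-2-yl)butyl]-3,5-dimethylphenoxy}dimethylsilane F2, whose softer leaving group favours attack by carbon. KHF2 in MeOH at rt would then remove only the aryl silyl group to give 4-[(1R,3S)-1-[(tert-butyldimethylsilyl)oxy]-4-iodo-3-(prop-1-en-2-yl)butyl]-3,5-dimethylphenol F3, and Cs2CO3 (1.1 equiv) in MeCN at 0.005 M, rt → 40 °C, would close the ring in the absence of fluoride; the route is rejoined at 12.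

**Further compounds**
F0 | step 8 | none | none
F1 | step 5 | (2S,4S)-4-{4-[(tert-butyldimethylsilyl)oxy]-2,6-dimethylphenyl}-4-hydroxy-2-(prop-1-en-2-yl)butyl 4-methylbenzenesulfonate | C=C(C)[C@@H](COS(=O)(=O)c1ccc(C)cc1)C[C@H](O)c1c(C)cc(O[Si](C)(C)C(C)(C)C)cc1C
F2 | step 7 | tert-butyl{4-[(1R,3S)-1-[(tert-butyldimethylsilyl)oxy]-4-iodo-3-(prop-1-en-2-yl)butyl]-3,5-dimethylphenoxy}dimethylsilane | C=C(C)[C@@H](CI)C[C@@H](O[Si](C)(C)C(C)(C)C)c1c(C)cc(O[Si](C)(C)C(C)(C)C)cc1C
F3 | step 7 | 4-[(1R,3S)-1-[(tert-butyldimethylsilyl)oxy]-4-iodo-3-(prop-1-en-2-yl)butyl]-3,5-dimethylphenol | C=C(C)[C@@H](CI)C[C@@H](O[Si](C)(C)C(C)(C)C)c1c(C)cc(O)cc1C
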